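**Retrosynthetic overview**
1. Target 20 ⇐ benzyl ester 19 (final hydrogenolysis) ⇐ depside ester C–O bond between acid 11 and phenol 16.
2. 11 and 16 both ⇐ one resorcylate, methyl 2-heptyl-4,6-dihydroxybenzoate 9, by O-alkylation and ester exchange (free 4-OH versus chelated 6-OH).
3. 9 ⇐ aromatisation of the cyclic 1,3-dione ester 6.
4. 6 ⇐ key C–C bond: intermolecular Michael addition of dimethyl malonate 4 to (E)-undec-3-en-2-one 3, then Claisen (Dieckmann) ring closure in the same flask; 3 ⇐ octanal + acetonyl ylide.
5. Ring order: the only ring built is the carbocycle of 6 (step 2), aromatised in step 3; it supplies both benzene rings.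

Assumption: the target has no stereocentre or other stereogenic element, so "single enantiomer" needs no stereocontrol; the stereocentres of 5, 6 and 8 (racemic) are erased on aromatisation.

**Route**

Step 1
Reactants: 1 octanal; 2 1-(triphenylphosphoranylidene)propan-2-one
Product: 3 (E)-undec-3-en-2-one
Conditions: 2 (1.1 eq), toluene, 90 °C, 16 h
Reagents that add atoms: none
Why: Wittig olefination with a stabilised acyl ylide gives the (E)-enone cleanly and avoids aldehyde self-aldol; the alkene geometry is consumed in step 2.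

Step 2
Reactants: 3 (E)-undec-3-en-2-one; 4 dimethyl malonate
Product: 6 racemic methyl 6-heptyl-2-hydroxy-4-oxocyclohex-2-ene-1-carboxylate, via Michael adduct 5 (not isolated)
Conditions: NaOMe (1.2 eq), MeOH, reflux, 4 h; then cold 1 M HCl
Reagents that add atoms: none
Why: Intermolecular Michael addition of sodiomalonate to the enone forms the key C–C bond, and the methyl-ketone enolate of 5 then closes the ring by intramolecular Claisen (Dieckmann) condensation, driven by the stabilised 1,3-dione enolate; the two new stereocentres (racemic, mainly trans) disappear in step 3.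

Step 3
Reactants: 6 racemic methyl 6-heptyl-2-hydroxy-4-oxocyclohex-2-ene-1-carboxylate; 7 bromine
Product: 9 methyl 2-heptyl-4,6-dihydroxybenzoate, via 3-bromo enol 8 (not isolated)
Conditions: Br2 (1.0 eq), DMF, 0 °C, 1 h; then 80 °C, 12 h
Reagents that add atoms: none
Why: Bromination at C3 between the two carbonyls, then enolisation and thermal loss of HBr (bromination–dehydrobromination aromatisation), gives the resorcylate with the ester kept because no hydrolytic medium is present.

Step 4
Reactants: 9 methyl 2-heptyl-4,6-dihydroxybenzoate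
Product: 10 methyl 2-heptyl-4,6-dimethoxybenzoate
Conditions: MeI (3 eq), K2CO3 (3 eq), DMF, 45 °C, 16 h
Reagents that add atoms: iodomethane, CI
Why: Williamson ether synthesis; excess MeI with K2CO3 in DMF also alkylates the hydrogen-bonded ortho hydroxyl.

Step 5
Reactants: 10 methyl 2-heptyl-4,6-dimethoxybenzoate
Product: 11 2-heptyl-4,6-dimethoxybenzoic acid
Conditions: KOH (6 eq), DMSO/H2O 4:1, 100 °C, 12 h; then cold 1 M HCl to pH 2
Reagents that add atoms: potassium hydroxide, [K+].[OH-] (its oxygen becomes the acid OH)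
Why: Saponification (BAc2) of the di-ortho-substituted ester needs poorly solvated hydroxide in hot aqueous DMSO, which leaves the aryl methyl ethers untouched.

Step 6
Reactants: 9 methyl 2-heptyl-4,6-dihydroxybenzoate
Product: 12 methyl 4-(benzyloxy)-2-heptyl-6-hydroxybenzoate
Conditions: BnBr (1.05 eq), K2CO3 (1.1 eq), acetone, reflux, 8 h
Reagents that add atoms: benzyl bromide, BrCc1ccccc1
Why: Regioselective Williamson etherification: the 4-OH is more acidic and free, whereas the 6-OH is chelated to the ester carbonyl, so one equivalent of BnBr gives the mono-ether.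

Step 7
Reactants: 12 methyl 4-(benzyloxy)-2-heptyl-6-hydroxybenzoate
Product: 13 methyl 4-(benzyloxy)-2-heptyl-6-methoxybenzoate
Conditions: MeI (2 eq), K2CO3 (2 eq), DMF, 45 °C, 16 h
Reagents that add atoms: iodomethane, CI
Why: Williamson ether synthesis on the chelated phenol under more forcing conditions; the benzyl ether and ester are inert.

Step 8
Reactants: 13 methyl 4-(benzyloxy)-2-heptyl-6-methoxybenzoate
Product: 14 4-(benzyloxy)-2-heptyl-6-methoxybenzoic acid
Conditions: KOH (6 eq), DMSO/H2O 4:1, 100 °C, 12 h; then cold 1 M HCl to pH 2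
Reagents that add atoms: potassium hydroxide, [K+].[OH-] (its oxygen becomes the acid OH)
Why: Saponification of the hindered ester as in step 5; benzyl and methyl aryl ethers are stable to hydroxide.

Step 9
Reactants: 14 4-(benzyloxy)-2-heptyl-6-methoxybenzoic acid
Product: 15 2-heptyl-4-hydroxy-6-methoxybenzoic acid
Conditions: H2 (1 atm), 10% Pd/C, EtOAc, rt, 3 h
Reagents that add atoms: none
Why: Catalytic hydrogenolysis of the benzyl aryl ether frees the 4-OH without touching the acid, methyl ether or arene.

Step 10
Reactants: 15 2-heptyl-4-hydroxy-6-methoxybenzoic acid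
Product: 16 benzyl 2-heptyl-4-hydroxy-6-methoxybenzoate
Conditions: BnBr (1.05 eq), KHCO3 (1.2 eq), DMF, rt, 16 h
Reagents that add atoms: benzyl bromide, BrCc1ccccc1
Why: Chemoselective SN2 O-alkylation of the carboxylate: bicarbonate deprotonates the acid (pKa about 4) but not the phenol (pKa about 9), and alkylation at the carboxylate oxygen is not slowed by the ortho substituents.

Step 11
Reactants: 11 2-heptyl-4,6-dimethoxybenzoic acid; 16 benzyl 2-heptyl-4-hydroxy-6-methoxybenzoate; 17 trifluoroacetic anhydride
Product: 19 benzyl 4-[(2-heptyl-4,6-dimethoxybenzoyl)oxy]-2-heptyl-6-methoxybenzoate, via mixed trifluoroacetic anhydride 18 (not isolated)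
Conditions: TFAA (4 eq), dry toluene, rt, 3 h; aq NaHCO3 work-up
Reagents that add atoms: none
Why: Mixed-anhydride esterification: the electron-rich hindered aroyl group of 18 is acylium-like and is transferred to the only free hydroxyl of 16, while any aryl trifluoroacetate formed is cleaved on work-up.

Step 12
Reactants: 19 benzyl 4-[(2-heptyl-4,6-dimethoxybenzoyl)oxy]-2-heptyl-6-methoxybenzoate
Product: 20 4-[(2-heptyl-4,6-dimethoxybenzoyl)oxy]-2-heptyl-6-methoxybenzoic acid
Conditions: H2 (1 atm), 10% Pd/C, EtOAc, rt, 2 h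
Reagents that add atoms: none
Why: Neutral hydrogenolysis of the benzyl ester releases the acid without cleaving the aryl ester (depside) link or the methyl ethers; no stereocentre is involved.

**Compound list**
1 | octanal | CCCCCCCC=O | starting material
2 | 1-(triphenylphosphoranylidene)propan-2-one | CC(=O)C=P(c1ccccc1)(c1ccccc1)c1ccccc1 | starting material
3 | (E)-undec-3-en-2-one | CCCCCCC/C=C/C(C)=O | intermediate
4 | dimethyl malonate | COC(=O)CC(=O)OC | starting material
5 | dimethyl 2-(2-oxoundecan-4-yl)propanedioate (racemic Michael adduct) | CCCCCCCC(CC(C)=O)C(C(=O)OC)C(=O)OC | intermediate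
6 | methyl 6-heptyl-2-hydroxy-4-oxocyclohex-2-ene-1-carboxylate (racemic, enol form of the 1,3-dione) | CCCCCCCC1CC(=O)C=C(O)C1C(=O)OC | intermediate
7 | bromine | BrBr | starting material
8 | methyl 3-bromo-6-heptyl-2-hydroxy-4-oxocyclohex-2-ene-1-carboxylate (racemic) | CCCCCCCC1CC(=O)C(Br)=C(O)C1C(=O)OC | intermediate
9 | methyl 2-heptyl-4,6-dihydroxybenzoate | CCCCCCCc1cc(O)cc(O)c1C(=O)OC | intermediate
10 | methyl 2-heptyl-4,6-dimethoxybenzoate | CCCCCCCc1cc(OC)cc(OC)c1C(=O)OC | intermediate
11 | 2-heptyl-4,6-dimethoxybenzoic acid | CCCCCCCc1cc(OC)cc(OC)c1C(=O)O | intermediate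
12 | methyl 4-(benzyloxy)-2-heptyl-6-hydroxybenzoate | CCCCCCCc1cc(OCc2ccccc2)cc(O)c1C(=O)OC | intermediate
13 | methyl 4-(benzyloxy)-2-heptyl-6-methoxybenzoate | CCCCCCCc1cc(OCc2ccccc2)cc(OC)c1C(=O)OC | intermediate
14 | 4-(benzyloxy)-2-heptyl-6-methoxybenzoic acid | CCCCCCCc1cc(OCc2ccccc2)cc(OC)c1C(=O)O | intermediate
15 | 2-heptyl-4-hydroxy-6-methoxybenzoic acid | CCCCCCCc1cc(O)cc(OC)c1C(=O)O | intermediate
16 | benzyl 2-heptyl-4-hydroxy-6-methoxybenzoate | CCCCCCCc1cc(O)cc(OC)c1C(=O)OCc1ccccc1 | intermediate
17 | trifluoroacetic anhydride | O=C(OC(=O)C(F)(F)F)C(F)(F)F | starting material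
18 | 2-heptyl-4,6-dimethoxybenzoic trifluoroacetic anhydride | CCCCCCCc1cc(OC)cc(OC)c1C(=O)OC(=O)C(F)(F)F | intermediate
19 | benzyl 4-[(2-heptyl-4,6-dimethoxybenzoyl)oxy]-2-heptyl-6-methoxybenzoate | CCCCCCCc1cc(OC(=O)c2c(CCCCCCC)cc(OC)cc2OC)cc(OC)c1C(=O)OCc1ccccc1 | intermediate
20 | 4-[(2-heptyl-4,6-dimethoxybenzoyl)oxy]-2-heptyl-6-methoxybenzoic acid | CCCCCCCc1cc(OC(=O)c2c(CCCCCCC)cc(OC)cc2OC)cc(OC)c1C(=O)O | target

**Totals**
Total step count: 12.
Longest linear sequence: 10 steps (1, 2, 3, 6, 7, 8, 9, 10, 11, 12).

**Three steps most likely to fail**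

Step 3 (aromatisation): one equivalent of bromine may over-brominate the electron-rich product ring or leave unreacted dione. The fallback sets out from 6 and comes back at 9. Compound 6 is treated with excess Br2 (3.2 eq) in AcOH at rt, so that bromination runs through aromatisation and on to methyl 3,5-dibromo-2-heptyl-4,6-dihydroxybenzoate F1, which is isolated by crystallisation. Both ring bromines are then removed by hydrogenolysis (H2, Pd/C, NaOAc, MeOH, rt) to give 9. This turns the over-bromination into the planned pathway.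

Step 5 (saponification of the di-ortho-substituted ester): hydrolysis may stall, or the electron-rich acid may decarboxylate if forced. The fallback sets out from 10 and comes back at 11. The ester is reduced with LiAlH4 (THF, reflux) to (2-heptyl-4,6-dimethoxyphenyl)methanol F2. This is oxidised with MnO2 (CH2Cl2, rt) to 2-heptyl-4,6-dimethoxybenzaldehyde F3. Pinnick oxidation (NaClO2, NaH2PO4, 2-methyl-2-butene, t-BuOH/H2O, rt) then gives 11, so no attack at the hindered ester carbonyl by hydroxide is needed.

Step 11 (depside coupling): the TFAA method may give low conversion or C-acylation of the phenol ring. The fallback sets out from 11 and comes back at 19. Acid 11 is converted with oxalyl chloride (cat. DMF, CH2Cl2, 0 °C to rt) into 2-heptyl-4,6-dimethoxybenzoyl chloride F4. This is coupled with phenol 16 under base-mediated acyl transfer (Et3N, cat. DMAP, CH2Cl2, rt) to give 19.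

**Further compounds**
F1 | step 3 | methyl 3,5-dibromo-2-heptyl-4,6-dihydroxybenzoate | CCCCCCCc1c(Br)c(O)c(Br)c(O)c1C(=O)OC
F2 | step 5 | (2-heptyl-4,6-dimethoxyphenyl)methanol | CCCCCCCc1cc(OC)cc(OC)c1CO
F3 | step 5 | 2-heptyl-4,6-dimethoxybenzaldehyde | CCCCCCCc1cc(OC)cc(OC)c1C=O
F4 | step 11 | 2-heptyl-4,6-dimethoxybenzoyl chloride | CCCCCCCc1cc(OC)cc(OC)c1C(Cl)=O
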